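The constants of the two mirror-image reactions are compared here by their ratio, the selectivity factor: if both substrates meet the same partner and free catalyst and each reacts in first order in itself, this ratio equals the ratio of the logarithmic falls of the two substrates from their charged shares, and the red and amber readings put it near 2.34.

in all of them: left-handed substrate 0.40 M; right-handed substrate 0.40 M; impurity 2.8 mM
- red: partner 1.2 M; free catalyst 5.6 mM; run made earlier
- amber: partner 1.2 M; free catalyst 13 mM; run made earlier
- teal: partner 1.8 M; free catalyst 8.4 mM; run made earlier
- flask: partner 1.20 M; free catalyst 8.4 mM; time 30 h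

| run | time / h | right-handed substrate / % | left-handed substrate / % |
|---|---|---|---|
| red | 2.00 | 37.9 | 27.1 |
| red | 6.00 | 27.1 | 11.1 |
| red | 12.0 | 18.7 | 5.7 |
| red | 15.0 | 15.8 | 4.6 |
| red | 25.0 | 13.0 | 1.5 |
| amber | 5.00 | 18.9 | 5.0 |
| amber | 10.0 | 10.0 | 0.2 |
| amber | 15.0 | 7.2 | 0.1 |
| amber | 20.0 | 5.3 | 0.4 |
| amber | 25.0 | 4.3 | 0 |
| teal | 2.00 | 27.1 | 13.0 |
| teal | 6.00 | 13.2 | 1.5 |
| teal | 12.0 | 4.6 | 0 |
| teal | 15.0 | 3.1 | 0.2 |
| teal | 25.0 | 1.3 | 0 |

(readings scatter by 0.5 percentage points)

- free catalyst is single-handed; left-handed substrate and right-handed substrate are mirror images of each other, charged as a racemate, each of them at the stated concentration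
- what was read earlier has a scatter of 0.5 percentage points, one standard deviation

- whether the excess of right-handed substrate over left-handed substrate among what is left of the two reaches 80 % by 30 h (yes / no)
- the highest excess of right-handed substrate over left-handed substrate among what is left of the two up to 30 h

How low must the right-handed substrate fall? An excess of 80 % means that c(right-handed substrate) stands 9.00 times above c(left-handed substrate), and with that selectivity factor the ratio is reached at one residue of right-handed substrate, the mark: 9.75 % of the two substrates charged together.

Does this flask get there in time? The teal run, with this flask's free catalyst, passes the mark between 6.00 h and 12.0 h, reading 13.2 % and then 4.6 %. Its partner charge is 1.50 times this flask's, so my own reckoning stretches those times by that ratio and places the crossing between 9.00 h and 18.0 h, earlier than 30 h. My reckoning answers yes, and it expects the excess to grow while the residue falls, which puts the top at the end of the allowed time.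

The forecast says yes, with a top of 88 % between 83 % and 93 %, holding that “excess depends only on conversion”.

The flask gives yes and a top of 87.3 %.

    2 free catalyst ⇌ resting dimer, settled at all times (K = 640 M⁻¹)
    partner + free catalyst + right-handed substrate → free catalyst + right-handed product (k = 0.0320 M⁻² s⁻¹)
    partner → decomposed reagent (k = 8.90 × 10⁻⁶ s⁻¹)
    free catalyst + impurity → spent catalyst (k = 3.20 M⁻¹ s⁻¹)
    partner + free catalyst + left-handed substrate → free catalyst + left-handed product (k = 0.0740 M⁻² s⁻¹)

The flask reaches the wanted excess at 18.6 h, just past the bracket of my reckoning, with 9.37 % of right-handed substrate left against the mark of 9.75 %. In the red run the reading of right-handed substrate at 25.0 h is 13.0 %, still above the same mark. In the flask at 1.46 h, the partner's half-life by the right-handed step is 12 h, shorter than the 22 h by decomposition alone. By 30.0 h the flask holds 0.328 M of decomposed reagent, and the partner is down to 11 % of its charge.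

The numbers in the tables were computed with constants of no real substance.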